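**Plan**
- Retrosynthesis: ring C is cut at O1–C2 and C4–C4a (flavone ⇐ 2-hydroxyaryl ynone ⇐ C4a-lithiated ring A + Weinreb ynamide of ring B); ring A is cut at C8a–C8, C7–C6 and C8a–C4a.
- Enabling feature: ring A is a benzene with oxygen on C5, C7 and C8a alternating with carbon on C6, C8 and C4a. A ketene carbonyl, a siloxyalkyne and a 3-siloxycyclobutenone deliver this 1,3,5-trioxygenated pattern with each prenyl group already on its carbon.
- Forward: one siloxyalkyne is made from prenyl bromide; part of it is joined with ketene to the cyclobutenone, and the two are fused thermally into ring A, the first ring formed.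
- The silyl ethers are exchanged for MOM ethers, C4a is lithiated and acylated with the ring B ynamide (ring B comes from 2,4-dihydroxybenzaldehyde), and acid closes ring C last while freeing all phenols.
- Stereochemistry: the target has no stereocentre and no stereogenic double bond; the transient quaternary carbon and diene geometry of the benzannulation vanish on aromatisation.

Key step: step 4

Remark: atom labels such as C4a and C8a follow flavone numbering of the target; after desilylation ring A is symmetric, so its two oxygens flanking C4a are equivalent and either may become O1.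

**Route**

Step 1
Reactants: 1 1-bromo-3-methylbut-2-ene (prenyl bromide); 2 ethynylmagnesium bromide
Product: 3 5-methylhex-4-en-1-yne
Conditions: HC≡CMgBr (2 equiv, THF), CuCl (5 mol %), 0 °C → rt; fractional distillation
Reagents that add atoms: none
Why: Copper-catalysed allyl–alkynyl cross-coupling of an alkynyl Grignard reagent with a primary allylic bromide should join the acetylide to the unhindered CH2 terminus and give the skipped enyne, the excess of Grignard reagent suppressing double coupling.

Step 2
Reactants: 3 5-methylhex-4-en-1-yne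
Product: 6 5-methyl-1-(triisopropylsilyloxy)hex-4-en-1-yne, via lithium acetylide 4 (not isolated), via lithium ynolate 5 (not isolated)
Conditions: n-BuLi, THF, −78 °C; t-BuOOLi (from t-BuOOH + LiN(SiMe3)2), −78 → 0 °C; TIPSOTf, −78 → 0 °C
Reagents that add atoms: tert-butyl hydroperoxide, CC(C)(C)OO; triisopropylsilyl trifluoromethanesulfonate, CC(C)[Si](OS(=O)(=O)C(F)(F)F)(C(C)C)C(C)C
Why: Julia ynolate synthesis (oxygen transfer from lithium tert-butyl peroxide to the lithium acetylide) followed by O-silylation with the bulky silyl triflate is the standard entry to triisopropylsilyl ynol ethers, and the acetylenic C–H is far more acidic than the allylic–propargylic CH2.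

Step 3
Reactants: 6 5-methyl-1-(triisopropylsilyloxy)hex-4-en-1-yne; 7 acetone
Product: 9 2-(3-methylbut-2-enyl)-3-(triisopropylsilyloxy)cyclobut-2-en-1-one, via ketene 8 (not isolated)
Conditions: acetone, hot-wire ketene generator (ca. 700 °C); ketene gas passed into 6, CH2Cl2, 0 °C → rt
Reagents that add atoms: none
Why: Thermal [2+2] cycloaddition of ketene to an electron-rich ynol ether, in which the nucleophilic alkyne carbon (β to oxygen, carrying prenyl) bonds to the ketene carbonyl carbon, should place prenyl on C2 and the siloxy group on C3 of the cyclobutenone.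

Step 4
Reactants: 9 2-(3-methylbut-2-enyl)-3-(triisopropylsilyloxy)cyclobut-2-en-1-one; 6 5-methyl-1-(triisopropylsilyloxy)hex-4-en-1-yne
Product: 14 2,4-bis(3-methylbut-2-enyl)-3,5-bis(triisopropylsilyloxy)phenol, via vinylketene 10 (not isolated), via vinylcyclobutenone 11 (not isolated), via dienylketene 12 (not isolated), via cyclohexadienone 13 (not isolated)
Conditions: 6 (1.3 equiv), toluene, sealed tube, argon, 80 → 110 °C
Reagents that add atoms: none
Why: Heating opens cyclobutenone 9 by 4π electrocyclic cleavage of its C1–C4 bond to the (1-siloxyvinyl)ketene 10, whose ketene C=C adds [2+2] to the ynol silyl ether 6 to give 4-vinylcyclobutenone 11; a second 4π opening gives dienylketene 12. The closest known reaction is the Danheiser benzannulation of cyclobutenones with trialkylsilyloxyalkynes, which gives resorcinol monosilyl ethers; the additional C3 siloxy group of 9 extends it to a phloroglucinol. Ring A, the only ring formed, closes by thermal 6π electrocyclisation of 12 (C8a–C4a bond) to cyclohexadienone 13, which tautomerises to the phenol, after the [2+2] step has made C8a–C8 and C7–C6. No stereocentre is created, since the quaternary carbon of 11 and the alkene geometry of 12 disappear on aromatisation, and a dienylketene of the wrong geometry can return through 11. The step needs a single regiochemical sense in the [2+2] addition (ketene carbonyl carbon to the prenyl-bearing alkyne carbon), which the polarisation of the siloxyalkyne, nucleophilic at the carbon β to oxygen, secures. A small excess of 6 keeps the vinylketene from acylating the product phenol.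

Step 5
Reactants: 14 2,4-bis(3-methylbut-2-enyl)-3,5-bis(triisopropylsilyloxy)phenol
Product: 15 2,4-bis(3-methylbut-2-enyl)benzene-1,3,5-triol
Conditions: Bu4NF, AcOH, THF, 0 °C, argon
Reagents that add atoms: none
Why: Fluoride-induced cleavage of the two aryl silyl ethers, buffered with acetic acid, should release the air-sensitive diprenylphloroglucinol as the neutral phenol without touching the prenyl groups.

Step 6
Reactants: 15 2,4-bis(3-methylbut-2-enyl)benzene-1,3,5-triol
Product: 16 1,3,5-tris(methoxymethoxy)-2,4-bis(3-methylbut-2-enyl)benzene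
Conditions: NaH, MOMCl, DMF, 0 °C → rt, argon
Reagents that add atoms: chloromethyl methyl ether, COCCl
Why: Williamson O-alkylation of the three phenoxides with the hard α-chloro ether should give the tris-acetal, whose MOM groups direct the metalation of step 10.

Step 7
Reactants: 17 2,4-dihydroxybenzaldehyde
Product: 18 2,4-bis(methoxymethoxy)benzaldehyde
Conditions: NaH, MOMCl, DMF, 0 °C → rt
Reagents that add atoms: chloromethyl methyl ether, COCCl
Why: Williamson O-alkylation under sodium hydride conditions should also alkylate the chelated 2-hydroxyl and give the bis-acetal.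

Step 8
Reactants: 18 2,4-bis(methoxymethoxy)benzaldehyde
Product: 19 1-ethynyl-2,4-bis(methoxymethoxy)benzene
Conditions: dimethyl (1-diazo-2-oxopropyl)phosphonate, K2CO3, MeOH, rt
Reagents that add atoms: dimethyl (1-diazo-2-oxopropyl)phosphonate, COP(=O)(OC)C(=[N+]=[N-])C(C)=O
Why: Seyferth–Gilbert homologation in its Ohira–Bestmann form converts an aryl aldehyde into the terminal alkyne under mildly basic conditions that leave aryl MOM ethers untouched.

Step 9
Reactants: 19 1-ethynyl-2,4-bis(methoxymethoxy)benzene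
Product: 21 3-[2,4-bis(methoxymethoxy)phenyl]-N-methoxy-N-methylprop-2-ynamide, via lithium acetylide 20 (not isolated)
Conditions: n-BuLi, THF, −78 °C; ClC(O)N(OMe)Me, −78 → 0 °C
Reagents that add atoms: N-methoxy-N-methylcarbamoyl chloride, CON(C)C(=O)Cl
Why: Acylation of a lithium acetylide with a carbamoyl chloride should give the Weinreb amide of the arylpropiolic acid directly.

Step 10
Reactants: 16 1,3,5-tris(methoxymethoxy)-2,4-bis(3-methylbut-2-enyl)benzene; 21 3-[2,4-bis(methoxymethoxy)phenyl]-N-methoxy-N-methylprop-2-ynamide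
Product: 23 3-[2,4-bis(methoxymethoxy)phenyl]-1-[2,4,6-tris(methoxymethoxy)-3,5-bis(3-methylbut-2-enyl)phenyl]prop-2-yn-1-one, via aryllithium 22 (not isolated)
Conditions: n-BuLi, TMEDA, THF, −20 → 0 °C; 21, −78 °C; AcOH quench at −78 °C
Reagents that add atoms: none
Why: Directed ortho-metalation at the only ring C–H, flanked by two MOM ethers, followed by 1,2-addition of the aryllithium to the Weinreb amide should give the ynone, because the chelated tetrahedral adduct collapses only on work-up and ring lithiation between two MOM ethers is faster than deprotonation of a prenyl CH2.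

Step 11
Reactants: 23 3-[2,4-bis(methoxymethoxy)phenyl]-1-[2,4,6-tris(methoxymethoxy)-3,5-bis(3-methylbut-2-enyl)phenyl]prop-2-yn-1-one
Product: 25 2-(2,4-dihydroxyphenyl)-5,7-dihydroxy-6,8-bis(3-methylbut-2-enyl)chromen-4-one, via pentahydroxy ynone 24 (not isolated)
Conditions: 3 M aq HCl, MeOH, 45 °C, argon; reaction stopped as soon as the last MOM group is gone
Reagents that add atoms: none
Why: Acid-catalysed acetal exchange transfers the five MOM groups to methanol and the freed ortho-hydroxy ynone should close ring C by 6-endo oxa-Michael addition (flavone synthesis from 2-hydroxyaryl ynones), acid activating the β-carbon and so disfavouring 5-exo closure to an aurone, while the two equivalent ortho oxygens lead to the same flavone.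

**Compound list**
1 | 1-bromo-3-methylbut-2-ene (prenyl bromide) | CC(C)=CCBr | starting material
2 | ethynylmagnesium bromide | C#C[Mg]Br | starting material
3 | 5-methylhex-4-en-1-yne | CC(C)=CCC#C | intermediate
4 | (5-methylhex-4-en-1-yn-1-yl)lithium, not isolated | [Li]C#CCC=C(C)C | intermediate
5 | lithium 5-methylhex-4-en-1-yn-1-olate, not isolated | [Li+].[O-]C#CCC=C(C)C | intermediate
6 | 5-methyl-1-(triisopropylsilyloxy)hex-4-en-1-yne | CC(C)=CCC#CO[Si](C(C)C)(C(C)C)C(C)C | intermediate
7 | acetone | CC(C)=O | starting material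
8 | ketene (ethenone), not isolated | C=C=O | intermediate
9 | 2-(3-methylbut-2-enyl)-3-(triisopropylsilyloxy)cyclobut-2-en-1-one | CC(C)=CCC1=C(O[Si](C(C)C)(C(C)C)C(C)C)CC1=O | intermediate
10 | 2-(3-methylbut-2-enyl)-3-(triisopropylsilyloxy)buta-1,3-dien-1-one (vinylketene), not isolated | O=C=C(CC=C(C)C)C(=C)O[Si](C(C)C)(C(C)C)C(C)C | intermediate
11 | 2,4-bis(3-methylbut-2-enyl)-3-(triisopropylsilyloxy)-4-[1-(triisopropylsilyloxy)ethenyl]cyclobut-2-en-1-one (racemic), not isolated | O=C1C(CC=C(C)C)=C(O[Si](C(C)C)(C(C)C)C(C)C)C1(CC=C(C)C)C(=C)O[Si](C(C)C)(C(C)C)C(C)C | intermediate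
12 | (3E)-2,4-bis(3-methylbut-2-enyl)-3,5-bis(triisopropylsilyloxy)hexa-1,3,5-trien-1-one (dienylketene), not isolated | O=C=C(CC=C(C)C)/C(O[Si](C(C)C)(C(C)C)C(C)C)=C(/CC=C(C)C)C(=C)O[Si](C(C)C)(C(C)C)C(C)C | intermediate
13 | 2,4-bis(3-methylbut-2-enyl)-3,5-bis(triisopropylsilyloxy)cyclohexa-2,4-dien-1-one, not isolated | O=C1CC(O[Si](C(C)C)(C(C)C)C(C)C)=C(CC=C(C)C)C(O[Si](C(C)C)(C(C)C)C(C)C)=C1CC=C(C)C | intermediate
14 | 2,4-bis(3-methylbut-2-enyl)-3,5-bis(triisopropylsilyloxy)phenol | CC(C)=CCc1c(O)cc(O[Si](C(C)C)(C(C)C)C(C)C)c(CC=C(C)C)c1O[Si](C(C)C)(C(C)C)C(C)C | intermediate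
15 | 2,4-bis(3-methylbut-2-enyl)benzene-1,3,5-triol | CC(C)=CCc1c(O)cc(O)c(CC=C(C)C)c1O | intermediate
16 | 1,3,5-tris(methoxymethoxy)-2,4-bis(3-methylbut-2-enyl)benzene | COCOc1cc(OCOC)c(CC=C(C)C)c(OCOC)c1CC=C(C)C | intermediate
17 | 2,4-dihydroxybenzaldehyde | O=Cc1ccc(O)cc1O | starting material
18 | 2,4-bis(methoxymethoxy)benzaldehyde | COCOc1ccc(C=O)c(OCOC)c1 | intermediate
19 | 1-ethynyl-2,4-bis(methoxymethoxy)benzene | COCOc1ccc(C#C)c(OCOC)c1 | intermediate
20 | {[2,4-bis(methoxymethoxy)phenyl]ethynyl}lithium, not isolated | [Li]C#Cc1ccc(OCOC)cc1OCOC | intermediate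
21 | 3-[2,4-bis(methoxymethoxy)phenyl]-N-methoxy-N-methylprop-2-ynamide | CON(C)C(=O)C#Cc1ccc(OCOC)cc1OCOC | intermediate
22 | [2,4,6-tris(methoxymethoxy)-3,5-bis(3-methylbut-2-enyl)phenyl]lithium, not isolated | [Li]c1c(OCOC)c(CC=C(C)C)c(OCOC)c(CC=C(C)C)c1OCOC | intermediate
23 | 3-[2,4-bis(methoxymethoxy)phenyl]-1-[2,4,6-tris(methoxymethoxy)-3,5-bis(3-methylbut-2-enyl)phenyl]prop-2-yn-1-one | COCOc1ccc(C#CC(=O)c2c(OCOC)c(CC=C(C)C)c(OCOC)c(CC=C(C)C)c2OCOC)c(OCOC)c1 | intermediate
24 | 3-(2,4-dihydroxyphenyl)-1-[2,4,6-trihydroxy-3,5-bis(3-methylbut-2-enyl)phenyl]prop-2-yn-1-one, not isolated | CC(C)=CCc1c(O)c(CC=C(C)C)c(O)c(C(=O)C#Cc2ccc(O)cc2O)c1O | intermediate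
25 | 2-(2,4-dihydroxyphenyl)-5,7-dihydroxy-6,8-bis(3-methylbut-2-enyl)chromen-4-one | CC(C)=CCc1c(O)c(CC=C(C)C)c2oc(-c3ccc(O)cc3O)cc(=O)c2c1O | target

**Step count**
Total: 11 steps. Longest linear sequence: 8 steps (steps 1–6, 10 and 11); the ring B branch (steps 7–9) joins at step 10.

**Steps most likely to fail**

Step 4. The cyclobutenone is a vinylogous silyl ester and may open too slowly below the temperature at which the ynol silyl ether isomerises to a silylketene. The siloxy-substituted vinylketene may also dimerise or acylate the product phenol instead of adding to the alkyne. The fallback abandons the annulation and builds the same ring A by aromatic metalation; it sets out from prenyl bromide 1 and returns at compound 16. Commercial phloroglucinol is converted (NaH, MOMCl, DMF) into 1,3,5-tris(methoxymethoxy)benzene F1. Lithiation between two MOM ethers (n-BuLi, THF, 0 °C) and alkylation with 1 gives 1,3,5-tris(methoxymethoxy)-2-(3-methylbut-2-enyl)benzene F2. A second lithiation–alkylation with 1 gives 16, which replaces steps 1 to 6.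

Step 10. Deprotonation may occur at a benzylic–allylic prenyl CH2 instead of the crowded ring position, the lithiation may stall, or the aryllithium may add in conjugate fashion to the ynamide. The fallback avoids any organometallic at ring A; it sets out from triol 15 and aldehyde 18 and returns at target 25. Roskamp homologation of 18 (ethyl diazoacetate, SnCl2 cat., CH2Cl2) gives ethyl 3-[2,4-bis(methoxymethoxy)phenyl]-3-oxopropanoate F3. Heating 15 with F3 without solvent (microwave, ca. 240 °C, minutes) is a thermal aroylketene (Mentzer-type) pyrone annulation, known for phloroglucinol with aroylacetates. It C-acylates the free ring position and closes ring C to 2-[2,4-bis(methoxymethoxy)phenyl]-5,7-dihydroxy-6,8-bis(3-methylbut-2-enyl)chromen-4-one F4. Acidic methanolysis as in step 11 then gives 25.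

Step 11. Protonation of a prenyl double bond and capture of the tertiary cation by the neighbouring 5- or 7-hydroxyl (chroman formation) may compete with acetal cleavage, and 5-exo closure to an aurone may compete with ring C formation. The fallback keeps the ring A oxygens silylated until a final fluoride step, so that no phenol next to a prenyl group meets acid; it sets out from phenol 14, with alkyne 19 as partner, and returns at target 25.
- Ortho-formylation of 14 (MgCl2, Et3N, paraformaldehyde, MeCN, reflux) gives 2-hydroxy-3,5-bis(3-methylbut-2-enyl)-4,6-bis(triisopropylsilyloxy)benzaldehyde F5.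
- Addition of lithium acetylide 20 (2.2 equiv, from 19 and n-BuLi) gives 3-[2,4-bis(methoxymethoxy)phenyl]-1-[2-hydroxy-3,5-bis(3-methylbut-2-enyl)-4,6-bis(triisopropylsilyloxy)phenyl]prop-2-yn-1-ol F6.
- Oxidation with MnO2 in CH2Cl2 gives 3-[2,4-bis(methoxymethoxy)phenyl]-1-[2-hydroxy-3,5-bis(3-methylbut-2-enyl)-4,6-bis(triisopropylsilyloxy)phenyl]prop-2-yn-1-one F7.
- Amine-mediated 6-endo cyclisation (Et2NH, EtOH, then warming) gives 2-[2,4-bis(methoxymethoxy)phenyl]-6,8-bis(3-methylbut-2-enyl)-5,7-bis(triisopropylsilyloxy)chromen-4-one F8.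
- HCl in MeOH at rt removes only the ring B acetals to give 2-(2,4-dihydroxyphenyl)-6,8-bis(3-methylbut-2-enyl)-5,7-bis(triisopropylsilyloxy)chromen-4-one F9.
- Bu4NF/AcOH in THF then gives 25.

**Further compounds**
F1 | step 4 | 1,3,5-tris(methoxymethoxy)benzene | COCOc1cc(OCOC)cc(OCOC)c1
F2 | step 4 | 1,3,5-tris(methoxymethoxy)-2-(3-methylbut-2-enyl)benzene | COCOc1cc(OCOC)c(CC=C(C)C)c(OCOC)c1
F3 | step 10 | ethyl 3-[2,4-bis(methoxymethoxy)phenyl]-3-oxopropanoate | CCOC(=O)CC(=O)c1ccc(OCOC)cc1OCOC
F4 | step 10 | 2-[2,4-bis(methoxymethoxy)phenyl]-5,7-dihydroxy-6,8-bis(3-methylbut-2-enyl)chromen-4-one | COCOc1ccc(-c2cc(=O)c3c(O)c(CC=C(C)C)c(O)c(CC=C(C)C)c3o2)c(OCOC)c1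
F5 | step 11 | 2-hydroxy-3,5-bis(3-methylbut-2-enyl)-4,6-bis(triisopropylsilyloxy)benzaldehyde | CC(C)=CCc1c(O)c(C=O)c(O[Si](C(C)C)(C(C)C)C(C)C)c(CC=C(C)C)c1O[Si](C(C)C)(C(C)C)C(C)C
F6 | step 11 | 3-[2,4-bis(methoxymethoxy)phenyl]-1-[2-hydroxy-3,5-bis(3-methylbut-2-enyl)-4,6-bis(triisopropylsilyloxy)phenyl]prop-2-yn-1-ol (racemic) | COCOc1ccc(C#CC(O)c2c(O)c(CC=C(C)C)c(O[Si](C(C)C)(C(C)C)C(C)C)c(CC=C(C)C)c2O[Si](C(C)C)(C(C)C)C(C)C)c(OCOC)c1
F7 | step 11 | 3-[2,4-bis(methoxymethoxy)phenyl]-1-[2-hydroxy-3,5-bis(3-methylbut-2-enyl)-4,6-bis(triisopropylsilyloxy)phenyl]prop-2-yn-1-one | COCOc1ccc(C#CC(=O)c2c(O)c(CC=C(C)C)c(O[Si](C(C)C)(C(C)C)C(C)C)c(CC=C(C)C)c2O[Si](C(C)C)(C(C)C)C(C)C)c(OCOC)c1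
F8 | step 11 | 2-[2,4-bis(methoxymethoxy)phenyl]-6,8-bis(3-methylbut-2-enyl)-5,7-bis(triisopropylsilyloxy)chromen-4-one | COCOc1ccc(-c2cc(=O)c3c(O[Si](C(C)C)(C(C)C)C(C)C)c(CC=C(C)C)c(O[Si](C(C)C)(C(C)C)C(C)C)c(CC=C(C)C)c3o2)c(OCOC)c1
F9 | step 11 | 2-(2,4-dihydroxyphenyl)-6,8-bis(3-methylbut-2-enyl)-5,7-bis(triisopropylsilyloxy)chromen-4-one | CC(C)=CCc1c(O[Si](C(C)C)(C(C)C)C(C)C)c(CC=C(C)C)c2oc(-c3ccc(O)cc3O)cc(=O)c2c1O[Si](C(C)C)(C(C)C)C(C)C
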